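The decalin is cut at C1–C10 (ring A) and C8–C9 (ring B), which leads back to the acyclic iodo enyne 16. The feature used is that C10, the quaternary carbon carrying C20, lies β to a carboxyl-level carbon on C9 (the later C11), while C8 carries the methylidene carbon C17 and can therefore come from a terminal alkyne. One radical chain operation closes ring A by 6-exo attack of the C1 radical on C10 and ring B by 6-exo-dig attack of the C9 radical on C8, which gives the trans-decalin with C8=C17 in place. The C4/C5 pair comes from an enantioselective Ireland–Claisen rearrangement, and C12–C16 from a chiral lactone.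

Key step: step 9

Atom numbers follow the labdane skeleton: ring A = C1–C5 and C10; ring B = C5–C10; C4 carries C19 (methyl) and C18 (carboxyl); C10 carries C20; C8 carries the methylidene carbon C17; C9 carries the chain C11–C15, with methyl C16 on C13 and the acetoxy group on C15.

Assumption: the (R,R) antipode of the bromoborane controller in step 3 is taken to give (2S,3S)-7; if the sense proves opposite, the equally available (S,S) antipode is used with no other change.

Step 1
Reactants: 1 5-chloropent-1-yne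
Product: 3 (E)-6-chloro-3-methylhex-2-en-1-ol, via alkenylalane 2 (not isolated)
Conditions: Me3Al, Cp2ZrCl2 (cat.), CH2Cl2, 0 °C → rt; then n-BuLi, (CH2O)n, THF, −78 °C → rt; aq. HCl
Reagents that add atoms: trimethylaluminium, C[Al](C)C; paraformaldehyde (as formaldehyde), C=O
Why: Zirconium-catalysed syn-carboalumination of the terminal alkyne (Negishi carboalumination) puts methyl on the internal carbon and aluminium on the terminus, and the derived alanate is hydroxymethylated with retention, so the E alkene (no stereocentre) follows from the syn addition.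

Step 2
Reactants: 3 (E)-6-chloro-3-methylhex-2-en-1-ol; 4 hex-5-ynoic acid
Product: 5 (E)-6-chloro-3-methylhex-2-en-1-yl hex-5-ynoate
Conditions: DCC, DMAP (cat.), CH2Cl2, 0 °C → rt
Reagents that add atoms: none
Why: Steglich esterification (carbodiimide activation, DMAP acyl transfer) joins the acid and the primary allylic alcohol without touching the alkyne, the chloride or the alkene geometry.

Step 3
Reactants: 5 (E)-6-chloro-3-methylhex-2-en-1-yl hex-5-ynoate
Product: 7 (2S,3S)-2-(but-3-yn-1-yl)-3-(3-chloropropyl)-3-methylpent-4-enoic acid, via boron ketene acetal 6 (not isolated)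
Conditions: (R,R)-2-bromo-4,5-diphenyl-1,3-bis{[3,5-bis(trifluoromethyl)phenyl]sulfonyl}-1,3,2-diazaborolidine (1.2 equiv), Et3N, toluene/hexane, −78 °C, then 4 °C, 3–5 d; aq. work-up
Reagents that add atoms: none
Why: Enantioselective Ireland–Claisen rearrangement: soft enolisation gives ketene acetal 6 with the butynyl group cis to the allyloxy oxygen, the chair [3,3] shift with the E allyl unit forms C4–C5 and fixes the quaternary C4 (methyl, vinyl, chloropropyl) and C5 in the anti-type relation, and the C2-symmetric sulfonamide ligand on boron selects the enolate face and so the absolute sense.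

Step 4
Reactants: 7 (2S,3S)-2-(but-3-yn-1-yl)-3-(3-chloropropyl)-3-methylpent-4-enoic acid; 8 dimethyl malonate
Product: 10 dimethyl 2-[(2S,3S)-2-(but-3-yn-1-yl)-3-(3-chloropropyl)-3-methylpent-4-enoyl]propanedioate, via acyl imidazolide 9 (not isolated)
Conditions: CDI, THF, rt → 40 °C; then dimethyl malonate, MgCl2, Et3N, MeCN, rt → 50 °C; aq. HCl
Reagents that add atoms: none
Why: The acid is activated as imidazolide 9, which C-acylates the magnesium enolate of dimethyl malonate (Claisen-type C-acylation) under conditions mild enough to leave the α stereocentre C5 untouched.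

Step 5
Reactants: 10 dimethyl 2-[(2S,3S)-2-(but-3-yn-1-yl)-3-(3-chloropropyl)-3-methylpent-4-enoyl]propanedioate
Product: 11 dimethyl 2-[(2S,3S)-2-(but-3-yn-1-yl)-3-(3-chloropropyl)-3-methyl-1-{[(trifluoromethyl)sulfonyl]oxy}pent-4-en-1-ylidene]propanedioate
Conditions: Tf2O, iPr2NEt, CH2Cl2, −78 → 0 °C
Reagents that add atoms: trifluoromethanesulfonic anhydride, O=S(=O)(OS(=O)(=O)C(F)(F)F)C(F)(F)F
Why: The acylmalonate is fully enolised towards C9, so O-sulfonylation of its enolate (enol triflate formation) gives the β-triflyloxy alkylidene malonate.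

Step 6
Reactants: 11 dimethyl 2-[(2S,3S)-2-(but-3-yn-1-yl)-3-(3-chloropropyl)-3-methyl-1-{[(trifluoromethyl)sulfonyl]oxy}pent-4-en-1-ylidene]propanedioate
Product: 12 dimethyl 2-[(3S,4S)-3-(but-3-yn-1-yl)-4-(3-chloropropyl)-4-methylhex-5-en-2-ylidene]propanedioate
Conditions: Me2CuLi (from MeLi and CuI, 1.2 equiv), THF/Et2O, −78 °C
Reagents that add atoms: lithium dimethylcuprate, [Li+].C[Cu-]C
Why: Addition–elimination of the Gilman cuprate at the β-carbon of the triflyloxy alkylidene malonate (cuprate coupling of an enol triflate) puts the C20 methyl on C10 faster than conjugate addition to the fully substituted product at −78 °C.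

Step 7
Reactants: 12 dimethyl 2-[(3S,4S)-3-(but-3-yn-1-yl)-4-(3-chloropropyl)-4-methylhex-5-en-2-ylidene]propanedioate
Product: 15 (2R,3R)-3-(but-3-yn-1-yl)-2-(3-chloropropyl)-6-methoxy-5-(methoxycarbonyl)-2,4-dimethyl-6-oxohex-4-enoic acid, via diol 13 (not isolated), via aldehyde 14 (not isolated)
Conditions: K2OsO4·2H2O (2 mol %), NaIO4, 2,6-lutidine, dioxane/H2O, rt; then NaClO2, NaH2PO4, 2-methyl-2-butene, t-BuOH/H2O, rt
Reagents that add atoms: sodium periodate, [Na+].[O-]I(=O)(=O)=O; sodium chlorite, [Na+].[O-]Cl=O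
Why: Lemieux–Johnson cleavage (osmium-catalysed dihydroxylation, periodate glycol cleavage) acts only on the electron-rich vinyl group, not on the electron-poor tetrasubstituted alkene or the alkyne, and Pinnick oxidation of the non-enolisable aldehyde 14 gives the C18 acid without touching C4 or C5.

Step 8
Reactants: 15 (2R,3R)-3-(but-3-yn-1-yl)-2-(3-chloropropyl)-6-methoxy-5-(methoxycarbonyl)-2,4-dimethyl-6-oxohex-4-enoic acid
Product: 16 (2R,3R)-3-(but-3-yn-1-yl)-2-(3-iodopropyl)-6-methoxy-5-(methoxycarbonyl)-2,4-dimethyl-6-oxohex-4-enoic acid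
Conditions: NaI, acetone, reflux
Reagents that add atoms: sodium iodide, [Na+].[I-]
Why: Finkelstein halide exchange (SN2, driven by precipitation of NaCl in acetone) turns the primary chloride at C1 into the iodide needed for radical generation.

Step 9
Reactants: 16 (2R,3R)-3-(but-3-yn-1-yl)-2-(3-iodopropyl)-6-methoxy-5-(methoxycarbonyl)-2,4-dimethyl-6-oxohex-4-enoic acid
Product: 17 (1R,4aS,8aR)-5,5-bis(methoxycarbonyl)-1,4a-dimethyl-6-methylidenedecahydronaphthalene-1-carboxylic acid
Conditions: (Me3Si)3SiH (1.3 equiv) and AIBN (0.2 equiv) by syringe pump over 8 h, benzene (0.005 M), 80 °C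
Reagents that add atoms: none
Why: Iodine abstraction by the silyl radical gives the primary C1 radical, which adds in a polarity-matched Giese fashion to C10, the β-carbon of the alkylidene malonate (6-exo-trig, ring A); the tertiary malonyl radical at C9 then adds to the internal alkyne carbon C8 (6-exo-dig, ring B), and the vinyl radical at C17 takes hydrogen from the silane and carries the chain. The closest known reaction type is the tandem hydride-mediated radical cyclization of an ω-iodoalkyl Michael acceptor that ends on an alkyne. C10 is set in a chair transition state for ring A in which the C5 side arm (C6) is equatorial; the ester cis to C5 forces H5 into the alkene plane (A(1,3) strain), so C9 is pseudo-equatorial and the C20 methyl axial, which leaves C6 and C9 trans-diequatorial and lets ring B close only trans-fused, while C9 carries two identical esters and is not yet a stereocentre. The step needs 6-exo addition to outrun 1,5-hydrogen transfer from C5–H and reduction of the C1 radical, and 6-exo-dig closure to outrun reduction of the malonyl radical; the doubly activated acceptor, the quaternary C4 in the tether and slow addition of the silane at high dilution are meant to secure this.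

Step 10
Reactants: 17 (1R,4aS,8aR)-5,5-bis(methoxycarbonyl)-1,4a-dimethyl-6-methylidenedecahydronaphthalene-1-carboxylic acid
Product: 18 (1R,4aS,5S,8aR)-5-(methoxycarbonyl)-1,4a-dimethyl-6-methylidenedecahydronaphthalene-1-carboxylic acid
Conditions: LiCl, H2O, DMSO, 150 °C
Reagents that add atoms: none
Why: Krapcho dealkoxycarbonylation removes one geminal ester, and the ester enolate left after loss of CO2 should be protonated at C9 from the α face, anti to the axial C20 methyl, which places the remaining ester (C11) equatorial as in the target.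

Step 11
Reactants: 18 (1R,4aS,5S,8aR)-5-(methoxycarbonyl)-1,4a-dimethyl-6-methylidenedecahydronaphthalene-1-carboxylic acid
Product: 19 (1R,4aS,5S,8aR)-5-(hydroxymethyl)-1,4a-dimethyl-6-methylidenedecahydronaphthalene-1-carboxylic acid
Conditions: LiBH4, THF, 0 → 45 °C; aq. HCl
Reagents that add atoms: none
Why: LiBH4 reduces the methyl ester (hydride reduction) but not the lithium carboxylate formed from the C18 acid, so only C11 reaches the alcohol level.

Step 12
Reactants: 19 (1R,4aS,5S,8aR)-5-(hydroxymethyl)-1,4a-dimethyl-6-methylidenedecahydronaphthalene-1-carboxylic acid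
Product: 20 (1R,4aS,5S,8aR)-5-(iodomethyl)-1,4a-dimethyl-6-methylidenedecahydronaphthalene-1-carboxylic acid
Conditions: PPh3, I2, imidazole, toluene, 0 → 60 °C; aq. NaHCO3/THF work-up
Reagents that add atoms: iodine, II
Why: Appel-type iodination (alkoxyphosphonium iodide, SN2 by iodide) converts the primary alcohol into the iodide, and the carboxylic acid is recovered from any mixed anhydride on bicarbonate work-up.

Step 13
Reactants: 21 (R)-4-methyldihydrofuran-2(3H)-one
Product: 22 (R)-4-bromo-3-methylbutanoic acid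
Conditions: HBr (33 % in AcOH), 60 °C
Reagents that add atoms: hydrogen bromide, Br
Why: Acid-mediated lactone ring opening: bromide attacks the O–CH2 carbon of the protonated lactone (SN2), remote from the stereocentre (the later C13), which is carried over from the chiral pool.

Step 14
Reactants: 22 (R)-4-bromo-3-methylbutanoic acid
Product: 23 (R)-4-bromo-3-methylbutan-1-ol
Conditions: BH3·SMe2, THF, 0 °C → rt; aq. work-up
Reagents that add atoms: none
Why: Borane reduces the carboxylic acid chemoselectively (acyloxyborane pathway) in the presence of the primary bromide.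

Step 15
Reactants: 23 (R)-4-bromo-3-methylbutan-1-ol
Product: 24 (R)-4-bromo-3-methylbutyl acetate
Conditions: Ac2O, pyridine, DMAP (cat.), CH2Cl2, 0 °C
Reagents that add atoms: acetic anhydride, CC(=O)OC(C)=O
Why: Acetylation (nucleophilic catalysis by DMAP) caps the primary alcohol as the acetate that the target carries.

Step 16
Reactants: 20 (1R,4aS,5S,8aR)-5-(iodomethyl)-1,4a-dimethyl-6-methylidenedecahydronaphthalene-1-carboxylic acid; 24 (R)-4-bromo-3-methylbutyl acetate
Product: 26 (1R,4aR,5S,8aR)-5-[(3S)-5-acetoxy-3-methylpentyl]-1,4a-dimethyl-6-methylidenedecahydronaphthalene-1-carboxylic acid, via alkylzinc bromide 25 (not isolated)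
Conditions: 24, Zn dust, LiCl, THF, 50 °C (3 equiv of 25; one is consumed by the acid); then 20, Ni(cod)2 (10 mol %), s-Bu-Pybox (20 mol %), DMA/THF, rt; dilute HCl
Reagents that add atoms: none
Why: Zinc insertion into the primary bromide gives the acetate-tolerant alkylzinc 25, and alkyl–alkyl Negishi coupling under zerovalent nickel (radical-type activation of the iodide, so little sensitivity to β-branching) joins C11 to C12 without touching C9 or C13.

Compound list
1 | 5-chloropent-1-yne | C#CCCCCl | starting material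
2 | (E)-(5-chloro-2-methylpent-1-en-1-yl)dimethylalane | C[Al](C)/C=C(\C)CCCCl | intermediate (not isolated)
3 | (E)-6-chloro-3-methylhex-2-en-1-ol | OC/C=C(\C)CCCCl | intermediate
4 | hex-5-ynoic acid | C#CCCCC(=O)O | starting material
5 | (E)-6-chloro-3-methylhex-2-en-1-yl hex-5-ynoate | C#CCCCC(=O)OC/C=C(\C)CCCCl | intermediate
6 | (4R,5R)-2-{[(1Z)-1-{[(2E)-6-chloro-3-methylhex-2-en-1-yl]oxy}hex-1-en-5-yn-1-yl]oxy}-4,5-diphenyl-1,3-bis{[3,5-bis(trifluoromethyl)phenyl]sulfonyl}-1,3,2-diazaborolidine (butynyl cis to the allyloxy oxygen) | C#CCC/C=C(\OC/C=C(\C)CCCCl)OB1N(S(=O)(=O)c2cc(cc(c2)C(F)(F)F)C(F)(F)F)[C@H](c2ccccc2)[C@@H](c2ccccc2)N1S(=O)(=O)c1cc(cc(c1)C(F)(F)F)C(F)(F)F | intermediate (not isolated)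
7 | (2S,3S)-2-(but-3-yn-1-yl)-3-(3-chloropropyl)-3-methylpent-4-enoic acid | C#CCC[C@@H]([C@](C)(C=C)CCCCl)C(=O)O | intermediate
8 | dimethyl malonate | COC(=O)CC(=O)OC | starting material
9 | 1-[(2S,3S)-2-(but-3-yn-1-yl)-3-(3-chloropropyl)-3-methylpent-4-enoyl]-1H-imidazole | C#CCC[C@@H]([C@](C)(C=C)CCCCl)C(=O)n1ccnc1 | intermediate (not isolated)
10 | dimethyl 2-[(2S,3S)-2-(but-3-yn-1-yl)-3-(3-chloropropyl)-3-methylpent-4-enoyl]propanedioate | C#CCC[C@@H]([C@](C)(C=C)CCCCl)C(=O)C(C(=O)OC)C(=O)OC | intermediate
11 | dimethyl 2-[(2S,3S)-2-(but-3-yn-1-yl)-3-(3-chloropropyl)-3-methyl-1-{[(trifluoromethyl)sulfonyl]oxy}pent-4-en-1-ylidene]propanedioate | C#CCC[C@@H]([C@](C)(C=C)CCCCl)C(OS(=O)(=O)C(F)(F)F)=C(C(=O)OC)C(=O)OC | intermediate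
12 | dimethyl 2-[(3S,4S)-3-(but-3-yn-1-yl)-4-(3-chloropropyl)-4-methylhex-5-en-2-ylidene]propanedioate | C#CCC[C@@H]([C@](C)(C=C)CCCCl)C(C)=C(C(=O)OC)C(=O)OC | intermediate
13 | dimethyl 2-[(3R,4R)-3-(but-3-yn-1-yl)-7-chloro-4-(1,2-dihydroxyethyl)-4-methylheptan-2-ylidene]propanedioate (mixture of carbinol epimers) | C#CCC[C@@H]([C@](C)(C(O)CO)CCCCl)C(C)=C(C(=O)OC)C(=O)OC | intermediate (not isolated)
14 | dimethyl 2-[(3R,4R)-3-(but-3-yn-1-yl)-7-chloro-4-formyl-4-methylheptan-2-ylidene]propanedioate | C#CCC[C@@H]([C@](C)(C=O)CCCCl)C(C)=C(C(=O)OC)C(=O)OC | intermediate (not isolated)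
15 | (2R,3R)-3-(but-3-yn-1-yl)-2-(3-chloropropyl)-6-methoxy-5-(methoxycarbonyl)-2,4-dimethyl-6-oxohex-4-enoic acid | C#CCC[C@@H]([C@](C)(C(=O)O)CCCCl)C(C)=C(C(=O)OC)C(=O)OC | intermediate
16 | (2R,3R)-3-(but-3-yn-1-yl)-2-(3-iodopropyl)-6-methoxy-5-(methoxycarbonyl)-2,4-dimethyl-6-oxohex-4-enoic acid | C#CCC[C@@H]([C@](C)(C(=O)O)CCCI)C(C)=C(C(=O)OC)C(=O)OC | intermediate
17 | (1R,4aS,8aR)-5,5-bis(methoxycarbonyl)-1,4a-dimethyl-6-methylidenedecahydronaphthalene-1-carboxylic acid | C=C1CC[C@@H]2[C@](C)(CCC[C@@]2(C)C(=O)O)C1(C(=O)OC)C(=O)OC | intermediate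
18 | (1R,4aS,5S,8aR)-5-(methoxycarbonyl)-1,4a-dimethyl-6-methylidenedecahydronaphthalene-1-carboxylic acid | C=C1CC[C@@H]2[C@](C)(CCC[C@@]2(C)C(=O)O)[C@H]1C(=O)OC | intermediate
19 | (1R,4aS,5S,8aR)-5-(hydroxymethyl)-1,4a-dimethyl-6-methylidenedecahydronaphthalene-1-carboxylic acid | C=C1CC[C@@H]2[C@](C)(CCC[C@@]2(C)C(=O)O)[C@H]1CO | intermediate
20 | (1R,4aS,5S,8aR)-5-(iodomethyl)-1,4a-dimethyl-6-methylidenedecahydronaphthalene-1-carboxylic acid | C=C1CC[C@@H]2[C@](C)(CCC[C@@]2(C)C(=O)O)[C@H]1CI | intermediate
21 | (R)-4-methyldihydrofuran-2(3H)-one [(R)-β-methyl-γ-butyrolactone] | O=C1OC[C@H](C)C1 | starting material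
22 | (R)-4-bromo-3-methylbutanoic acid | BrC[C@H](C)CC(=O)O | intermediate
23 | (R)-4-bromo-3-methylbutan-1-ol | BrC[C@H](C)CCO | intermediate
24 | (R)-4-bromo-3-methylbutyl acetate | BrC[C@H](C)CCOC(C)=O | intermediate
25 | [(R)-4-acetoxy-2-methylbutyl]zinc bromide | Br[Zn]C[C@H](C)CCOC(C)=O | intermediate (not isolated)
26 | (1R,4aR,5S,8aR)-5-[(3S)-5-acetoxy-3-methylpentyl]-1,4a-dimethyl-6-methylidenedecahydronaphthalene-1-carboxylic acid | C=C1CC[C@@H]2[C@](C)(CCC[C@@]2(C)C(=O)O)[C@H]1CC[C@H](C)CCOC(C)=O | target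

Total steps: 16. Longest linear sequence: 13 (steps 1–12 and 16).

Steps most likely to fail

Step 9. The chain may be cut short: the malonyl radical at C9 can take hydrogen from the silane before it reaches the alkyne, or the C1 radical can be reduced or lost by 1,5-hydrogen transfer from C5–H before it adds to the hindered C10. Fallback, from 16: an iodine-atom-transfer cascade without any hydride donor ((Bu3Sn)2 10 mol %, sunlamp, benzene, 80 °C), in which the vinyl radical at C17 ends the sequence by taking iodine from another molecule of 16, should give the vinyl iodide (1R,4aS,8aR)-6-(iodomethylidene)-5,5-bis(methoxycarbonyl)-1,4a-dimethyldecahydronaphthalene-1-carboxylic acid F1 as an E/Z mixture. Reduction of the C–I bond of F1 ((Me3Si)3SiH, AIBN, benzene, 80 °C) then returns to 17.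

Step 16. Activation of the β-branched, neopentyl-like iodide may be slow, and protonolysis of the zinc reagent by the free acid may lead to reduction or elimination instead of coupling. Fallback, from 23 and 20: a polar copper-catalysed Grignard coupling with a silyl-protected fragment, the acetate being put on last. Silylation of 23 (t-BuMe2SiCl, imidazole, DMF) gives (R)-(4-bromo-3-methylbutoxy)(tert-butyl)dimethylsilane F2. Mg in THF gives the Grignard reagent [(R)-4-{[tert-butyl(dimethyl)silyl]oxy}-2-methylbutyl]magnesium bromide F3. F3 (3 equiv) with 20 and Li2CuCl4 (cat.), THF, −20 → 0 °C, gives (1R,4aR,5S,8aR)-5-[(3S)-5-{[tert-butyl(dimethyl)silyl]oxy}-3-methylpentyl]-1,4a-dimethyl-6-methylidenedecahydronaphthalene-1-carboxylic acid F4. Bu4NF in THF gives the hydroxy acid (1R,4aR,5S,8aR)-5-[(3S)-5-hydroxy-3-methylpentyl]-1,4a-dimethyl-6-methylidenedecahydronaphthalene-1-carboxylic acid F5, and Ac2O/pyridine returns to 26.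

Step 3. Face selection by the boron controller may be incomplete or of the wrong sense, or the rearrangement of the hindered ketene acetal may be too slow. Fallback, from 5: the achiral Ireland–Claisen rearrangement (LDA 2.2 equiv, Me3SiCl, THF, −78 °C → rt; then K2CO3, MeOH to take silicon off the alkyne and the acid), whose kinetic lithium enolate has the same geometry, gives the racemic acid rac-(2S*,3S*)-2-(but-3-yn-1-yl)-3-(3-chloropropyl)-3-methylpent-4-enoic acid F6. Classical resolution by crystallisation with 1-phenylethylamine (one enantiomer, whichever gives the less soluble salt with 7) gives the 1-phenylethylammonium (2S,3S)-carboxylate F7, and acidification returns to 7.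

Further compounds
F1 | step 9 | (1R,4aS,8aR)-6-(iodomethylidene)-5,5-bis(methoxycarbonyl)-1,4a-dimethyldecahydronaphthalene-1-carboxylic acid (E/Z mixture) | IC=C1CC[C@@H]2[C@](C)(CCC[C@@]2(C)C(=O)O)C1(C(=O)OC)C(=O)OC
F2 | step 16 | (R)-(4-bromo-3-methylbutoxy)(tert-butyl)dimethylsilane | BrC[C@H](C)CCO[Si](C)(C)C(C)(C)C
F3 | step 16 | [(R)-4-{[tert-butyl(dimethyl)silyl]oxy}-2-methylbutyl]magnesium bromide | Br[Mg]C[C@H](C)CCO[Si](C)(C)C(C)(C)C
F4 | step 16 | (1R,4aR,5S,8aR)-5-[(3S)-5-{[tert-butyl(dimethyl)silyl]oxy}-3-methylpentyl]-1,4a-dimethyl-6-methylidenedecahydronaphthalene-1-carboxylic acid | C=C1CC[C@@H]2[C@](C)(CCC[C@@]2(C)C(=O)O)[C@H]1CC[C@H](C)CCO[Si](C)(C)C(C)(C)C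
F5 | step 16 | (1R,4aR,5S,8aR)-5-[(3S)-5-hydroxy-3-methylpentyl]-1,4a-dimethyl-6-methylidenedecahydronaphthalene-1-carboxylic acid | C=C1CC[C@@H]2[C@](C)(CCC[C@@]2(C)C(=O)O)[C@H]1CC[C@H](C)CCO
F6 | step 3 | rac-(2S*,3S*)-2-(but-3-yn-1-yl)-3-(3-chloropropyl)-3-methylpent-4-enoic acid (1:1 mixture of 7 and its enantiomer) | C#CCC[C@@H]([C@](C)(C=C)CCCCl)C(=O)O.C#CCC[C@H]([C@@](C)(C=C)CCCCl)C(=O)O
F7 | step 3 | 1-phenylethylammonium (2S,3S)-2-(but-3-yn-1-yl)-3-(3-chloropropyl)-3-methylpent-4-enoate (hand of the amine not drawn) | C#CCC[C@@H]([C@](C)(C=C)CCCCl)C(=O)[O-].CC([NH3+])c1ccccc1
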